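If we want to know what stands at the end of these flasks, we should ask first how the free catalyst's equilibrium divides the pool of substrate and intermediate, and then how much of that pool the second catalyst drains to product during the run.

common to all: substrate 2.0 M; partner 2.20 M; free catalyst 2.0 mM; second catalyst 50 mM; time 8.0 h

| flask | temperature |
|---|---|
| grey | 35 °C |
| violet | 60 °C |

    substrate + free catalyst ⇌ free catalyst + intermediate (K1 = 2.0, k1 = 834 M⁻¹ h⁻¹, Ea1 = 52.0 kJ mol⁻¹, ΔH1 = −34.0 kJ mol⁻¹)
    partner + second catalyst + intermediate → second catalyst + product (k2 = 0.139 M⁻² h⁻¹, Ea2 = 58.0 kJ mol⁻¹)
    second catalyst → spent catalyst A (k3 = 0.170 h⁻¹, Ea3 = 102 kJ mol⁻¹)
    second catalyst + product → spent catalyst B (k4 = 0.0101 M⁻¹ h⁻¹, Ea4 = 66.0 kJ mol⁻¹)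
    (constants at 35 °C)

1. which of these there is most of at the end, counted by the substrate in it, grey (product / intermediate / substrate)
2. which of these there is most of at the end, counted by the substrate in it, violet (product / intermediate / substrate)
3. how much there is at the end of the one of these that leads, in percent of the substrate charged: grey
4. how much there is at the end of the one of these that leads, in percent of the substrate charged: violet

The free catalyst interconverts substrate and intermediate. The second catalyst joins partner to intermediate to give product, and it dies by itself to spent catalyst A or with product to spent catalyst B.

We build grey first, starting with the free catalyst's step. The pool of substrate plus intermediate relaxes with a time of 0.400 h, short against the run, so we treat it as a pre-equilibrium: the intermediate holds 66.7% of the pool.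

Next we add the product step and let the second catalyst live on for the moment. The pool then drains at a rate constant times [partner], times that share, times [second catalyst], and over the run it loses 8.15%.

Now the second catalyst dies at 0.170 h⁻¹. What counts is the time integral of its concentration, the dose, which comes to 787 M·s instead of 1440 M·s. The drain, the share of the pool that the whole dose turns into product, falls to 4.46%. We drop the death by product, because its constant times the whole substrate charge, 0.0202 h⁻¹, is less than the death by itself.

Then we go round once more: the first answer lowers pool and partner during the run, so we put in their means between start and end. The drain becomes 4.27%, and grey ends with intermediate in the lead at 63.8%.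

Violet goes the same way with warmed constants. The relaxation time is 0.0555 h, again short. The equilibrium constant falls to 0.739, so the intermediate's share is 42.5%. The death constant rises to 3.37 h⁻¹ and the product constant to 0.760 M⁻² h⁻¹. The dose shrinks to 53.4 M·s, the drain to 1.05%, and after the second round to 1.04%. Violet therefore ends with substrate in the lead at 56.9%.

The forecast gives intermediate at 64% for grey and substrate at 57% for violet, on this ground: “So substrate and intermediate sit at equilibrium, and only the slow drain to product changes the pool.”

The simulation gives intermediate at 64.0% in grey and substrate at 57.0% in violet. In violet the second catalyst stood at 0% after 4.00 h, with product already at 0.878%. A repeat of violet at 45 °C has a dose of 300 M·s. Its first-round drain is 2.95%, less than grey's 4.46%, and its second-round drain is 2.87%. That flask ended with product at 2.59%.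

Its constants were chosen freely; the flask was simulated.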